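**Retrosynthetic overview**
- The target is the 3-O-syringate of a (2R,3R)-flavan-3-ol. The last disconnections are the five O-benzyl groups (hydrogenolysis) and the O3 ester (acylation with O-benzylsyringic acid).
- Feature used: O1 joins the benzylic stereocentre C2 to the sp2 carbon C8a of ring A. Ring C is the only ring built, and it is closed at O1–C8a by aryl C–O coupling. No bond at C2 or C3 breaks, so a syn (1R,2R) open-chain diol mono-ether becomes the 2,3-cis flavan.
- C2 is set by Felkin–Anh reduction of an α-silyloxy aryl ketone. That ketone comes from a ring B aryl Grignard reagent and a Weinreb amide (C1'–C2 bond).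
- C3 and the C3–C4 bond come from an auxiliary-controlled glycolate alkylation with the ring A benzylic bromide. The bromide is made from 5-bromoresorcinol by benzylation, formylation, reduction and bromination.
- O3 carries a triisopropylsilyl group from the start. The two oxygens are therefore never equivalent, and this group is much slower than tert-butyldimethylsilyl to shift to a neighbouring alkoxide.

Key step: step 12

Remark: flavan numbering is used for the open-chain compounds too (O1, C2, C3, C4, C4a, C5–C8, C8a; ring A = benzo ring, ring B = 2-aryl group, ring C = pyran ring). Reading the SMILES gives (2R,3R), the 2,3-cis series.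

Step 1
Reactants: 1 5-bromoresorcinol
Product: 2 1,3-bis(benzyloxy)-5-bromobenzene
Conditions: BnBr (2.2 equiv), K2CO3, DMF, 60 °C
Reagents that add atoms: benzyl bromide, BrCc1ccccc1
Why: Williamson ether synthesis, in which both phenoxides are alkylated by SN2 on benzyl bromide while the aryl bromide needed for the ring closure stays inert.

Step 2
Reactants: 2 1,3-bis(benzyloxy)-5-bromobenzene
Product: 4 2,4-bis(benzyloxy)-6-bromobenzaldehyde, via aryl iminium chloride 3 (not isolated)
Conditions: POCl3, DMF, 0 → 80 °C; then H2O, 0 °C → rt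
Reagents that add atoms: N,N-dimethylformamide, CN(C)C=O (formyl carbon); water, O (carbonyl oxygen); phosphoryl chloride, O=P(Cl)(Cl)Cl (chloride counter-ion of 3 only)
Why: Vilsmeier–Haack formylation, in which the chloroiminium ion should attack para to one benzyloxy group and ortho to the other (next to bromine) rather than between the two benzyloxy groups, as is typical of 5-substituted resorcinol diethers, and hydrolysis of 3 releases the aldehyde.

Step 3
Reactants: 4 2,4-bis(benzyloxy)-6-bromobenzaldehyde
Product: 5 [2,4-bis(benzyloxy)-6-bromophenyl]methanol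
Conditions: NaBH4, THF–MeOH, 0 °C
Reagents that add atoms: none
Why: Borohydride reduction of an aromatic aldehyde, which leaves the aryl bromide and the benzyl ethers untouched.

Step 4
Reactants: 5 [2,4-bis(benzyloxy)-6-bromophenyl]methanol
Product: 6 1,5-bis(benzyloxy)-3-bromo-2-(bromomethyl)benzene
Conditions: PBr3 (0.4 equiv), CH2Cl2, 0 °C; cold aq NaHCO3 wash, used at once
Reagents that add atoms: phosphorus tribromide, BrP(Br)Br
Why: Bromination of a benzylic alcohol through its phosphite ester (SN2 by bromide); the electron-rich product is labile and is therefore carried on without chromatography.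

Step 5
Reactants: 7 glycolic acid
Product: 9 (triisopropylsilyloxy)acetic acid, via bis-silylated glycolate 8 (not isolated)
Conditions: TIPSCl (2.2 equiv), imidazole, DMF, rt; aqueous work-up; then K2CO3, MeOH–THF–H2O, rt; aq HCl to pH 3–4
Reagents that add atoms: chlorotriisopropylsilane, CC(C)[Si](Cl)(C(C)C)C(C)C
Why: Silylation of hydroxyl and carboxyl groups followed by selective solvolysis of the far more labile silyl ester leaves the silyl ether that marks O3 throughout.

Step 6
Reactants: 9 (triisopropylsilyloxy)acetic acid; 10 (S)-4-benzyl-2-oxazolidinone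
Product: 12 (4S)-4-benzyl-3-[(triisopropylsilyloxy)acetyl]oxazolidin-2-one, via mixed pivalic anhydride 11 (not isolated)
Conditions: PivCl, Et3N, THF, −20 °C; then LiCl, 10, −20 °C → rt
Reagents that add atoms: pivaloyl chloride, CC(C)(C)C(=O)Cl (atoms held only in intermediate 11)
Why: N-acylation of the oxazolidinone through a mixed anhydride (LiCl/Et3N variant), the nucleophile choosing the unhindered glycolyl carbonyl over the pivaloyl one.

Step 7
Reactants: 12 (4S)-4-benzyl-3-[(triisopropylsilyloxy)acetyl]oxazolidin-2-one; 6 1,5-bis(benzyloxy)-3-bromo-2-(bromomethyl)benzene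
Product: 14 (4S)-4-benzyl-3-[(2R)-3-[2,4-bis(benzyloxy)-6-bromophenyl]-2-(triisopropylsilyloxy)propanoyl]oxazolidin-2-one, via sodium (Z)-enolate 13 (not isolated)
Conditions: 12 (1.3 equiv), NaN(SiMe3)2, THF, −78 °C; then 6, −78 → −40 °C
Reagents that add atoms: sodium bis(trimethylsilyl)amide, C[Si](C)(C)[N-][Si](C)(C)C.[Na+] (sodium held only in intermediate 13)
Why: Evans-type asymmetric alkylation of a glycolate imide, in which the chelated (Z)-sodium enolate is shielded on one face by the C4 benzyl group of the (S)-auxiliary, so the very reactive benzylic bromide enters from the other face, forms C3–C4 and sets C3 as (R).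

Step 8
Reactants: 14 alkylated imide
Product: 15 (2R)-3-[2,4-bis(benzyloxy)-6-bromophenyl]-N-methoxy-N-methyl-2-(triisopropylsilyloxy)propanamide
Conditions: MeNH(OMe)·HCl, AlMe3, CH2Cl2, 0 °C → rt
Reagents that add atoms: N,O-dimethylhydroxylamine hydrochloride, CNOC.Cl
Why: Weinreb transamidation with the aluminium amide made in the flask, which attacks the exocyclic imide carbonyl, releases the auxiliary for re-use and does not touch C3.

Step 9
Reactants: 16 4-bromocatechol
Product: 17 1,2-bis(benzyloxy)-4-bromobenzene
Conditions: BnBr (2.2 equiv), K2CO3, DMF, 60 °C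
Reagents that add atoms: benzyl bromide, BrCc1ccccc1
Why: Williamson ether synthesis on both catechol oxygens, giving the ring B halide in the same protecting-group scheme as ring A.

Step 10
Reactants: 17 1,2-bis(benzyloxy)-4-bromobenzene; 15 Weinreb amide
Product: 19 (2R)-1-[3,4-bis(benzyloxy)phenyl]-3-[2,4-bis(benzyloxy)-6-bromophenyl]-2-(triisopropylsilyloxy)propan-1-one, via arylmagnesium bromide 18 (not isolated)
Conditions: 17, Mg turnings, THF, 50 °C; solution decanted from Mg; then 15, THF, 0 °C → rt; aq NH4Cl
Reagents that add atoms: magnesium, [Mg] (held only in intermediate 18)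
Why: Weinreb ketone synthesis, in which the aryl Grignard reagent adds once, the magnesium-chelated tetrahedral adduct holds until the quench so that neither over-addition nor enolisation at C3 can occur, and no exchange with the ring A bromide is expected.

Step 11
Reactants: 19 α-silyloxy aryl ketone
Product: 20 (1R,2R)-1-[3,4-bis(benzyloxy)phenyl]-3-[2,4-bis(benzyloxy)-6-bromophenyl]-2-(triisopropylsilyloxy)propan-1-ol (syn; free hydroxyl at C2, silyl ether at O3)
Conditions: LiBH(s-Bu)3, THF, −78 → −40 °C; aq NH4Cl added cold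
Reagents that add atoms: none
Why: Felkin–Anh (polar model) reduction, in which the bulky, poorly coordinating silyloxy group stands perpendicular to the carbonyl plane and the hindered hydride enters anti to it past the C3 hydrogen, setting C2 as (R) and giving the syn alcohol, while the cold quench prevents a silyl shift in the alkoxide.

Step 12
Reactants: 20 syn bromo alcohol
Product: 21 (2R,3R)-5,7-bis(benzyloxy)-2-[3,4-bis(benzyloxy)phenyl]-3-(triisopropylsilyloxy)chroman (3-O-triisopropylsilyl-5,7,3',4'-tetra-O-benzyl-(−)-epicatechin)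
Conditions: CuI (10 mol %), 3,4,7,8-tetramethyl-1,10-phenanthroline (20 mol %), Cs2CO3 (2 equiv), 4 Å molecular sieves, toluene (dilute), 100–110 °C, argon
Reagents that add atoms: none
Why: The carbonate removes the C2 hydroxyl proton, the alkoxide binds phenanthroline-ligated monovalent copper, the C8a–Br bond adds oxidatively to give a seven-membered trivalent copper metallacycle, and reductive elimination forms O1–C8a; this is an intramolecular Ullmann-type (Buchwald-type) etherification of an aryl bromide by a secondary alcohol, an established way to chromans in which benzylic carbinols keep their configuration. Ring C closes in the six-membered mode at the sp2 carbon C8a with the leaving bromide outside the ring (formally 6-exo), and C8a lies meta to both benzyloxy groups, so resonance donation does not slow the oxidative addition. No stereocentre is created, because only O–H and C8a–Br break: C2 (R) and C3 (R) are carried over, syn becomes 2,3-cis, and the basic, non-ionising medium gives the electron-rich benzylic C2 no route to the trans flavan. The step needs O1 and not O3 to couple, which the O3 silyl ether secures; triisopropylsilyl is chosen because a 1,2 oxygen-to-oxygen silyl shift in the hot alkoxide would free O3 for the easier five-membered closure, and this group resists that shift far better than smaller silyl groups. It also needs the alkoxide to keep its carbinol hydrogen, which copper favours because its alkoxides are much less prone to β-hydride elimination than palladium alkoxides, and excluding air prevents oxidation to the ketone.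

Step 13
Reactants: 21 silyl-protected flavan
Product: 22 (2R,3R)-5,7-bis(benzyloxy)-2-[3,4-bis(benzyloxy)phenyl]chroman-3-ol (5,7,3',4'-tetra-O-benzyl-(−)-epicatechin)
Conditions: n-Bu4NF, THF, 0 °C → rt (40 °C if slow)
Reagents that add atoms: none
Why: Fluoride-induced desilylation at silicon, which breaks no C–O bond, so both stereocentres and the aryl benzyl ethers are kept.

Step 14
Reactants: 23 syringic acid
Product: 25 4-(benzyloxy)-3,5-dimethoxybenzoic acid, via benzyl ester 24 (not isolated)
Conditions: BnBr (2.3 equiv), K2CO3, DMF, 70 °C; aqueous work-up; then NaOH, MeOH–H2O, reflux; aq HCl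
Reagents that add atoms: benzyl bromide, BrCc1ccccc1; sodium hydroxide, [Na+].[OH-] (one carboxyl oxygen)
Why: Williamson benzylation of phenol and carboxylate followed by saponification of the benzyl ester masks the free phenol that would otherwise compete in the acylation.

Step 15
Reactants: 22 tetra-O-benzyl-(−)-epicatechin; 25 4-(benzyloxy)-3,5-dimethoxybenzoic acid
Product: 26 (2R,3R)-5,7-bis(benzyloxy)-2-[3,4-bis(benzyloxy)phenyl]chroman-3-yl 4-(benzyloxy)-3,5-dimethoxybenzoate
Conditions: 25 (1.5 equiv), DCC, DMAP, CH2Cl2, 0 °C → rt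
Reagents that add atoms: none
Why: Steglich esterification, in which the acylpyridinium ion acylates the hindered axial O3 without breaking the C3–O bond, so the configuration is retained.

Step 16
Reactants: 26 penta-O-benzyl ester
Product: 27 (2R,3R)-2-(3,4-dihydroxyphenyl)-5,7-dihydroxychroman-3-yl 4-hydroxy-3,5-dimethoxybenzoate (CNP0128506.1)
Conditions: H2 (1 atm), Pd(OH)2/C, THF–MeOH, rt
Reagents that add atoms: none
Why: Catalytic hydrogenolysis of the five O-benzyl ethers under neutral conditions, which should spare the aryl ester, the methyl ethers and the cyclic C2–O1 bond and gives C2 no chance to epimerise.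

**Compound list**
1 | 5-bromoresorcinol | Oc1cc(O)cc(Br)c1 | starting material
2 | 1,3-bis(benzyloxy)-5-bromobenzene | Brc1cc(OCc2ccccc2)cc(OCc2ccccc2)c1 | intermediate
3 | [2,4-bis(benzyloxy)-6-bromobenzylidene]dimethyliminium chloride | C[N+](C)=Cc1c(Br)cc(OCc2ccccc2)cc1OCc1ccccc1.[Cl-] | intermediate
4 | 2,4-bis(benzyloxy)-6-bromobenzaldehyde | O=Cc1c(Br)cc(OCc2ccccc2)cc1OCc1ccccc1 | intermediate
5 | [2,4-bis(benzyloxy)-6-bromophenyl]methanol | OCc1c(Br)cc(OCc2ccccc2)cc1OCc1ccccc1 | intermediate
6 | 1,5-bis(benzyloxy)-3-bromo-2-(bromomethyl)benzene | BrCc1c(Br)cc(OCc2ccccc2)cc1OCc1ccccc1 | intermediate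
7 | glycolic acid | OCC(=O)O | starting material
8 | triisopropylsilyl (triisopropylsilyloxy)acetate | CC(C)[Si](OCC(=O)O[Si](C(C)C)(C(C)C)C(C)C)(C(C)C)C(C)C | intermediate
9 | (triisopropylsilyloxy)acetic acid | CC(C)[Si](OCC(=O)O)(C(C)C)C(C)C | intermediate
10 | (S)-4-benzyl-2-oxazolidinone | O=C1N[C@@H](Cc2ccccc2)CO1 | starting material
11 | pivalic (triisopropylsilyloxy)acetic anhydride | CC(C)[Si](OCC(=O)OC(=O)C(C)(C)C)(C(C)C)C(C)C | intermediate
12 | (4S)-4-benzyl-3-[(triisopropylsilyloxy)acetyl]oxazolidin-2-one | CC(C)[Si](OCC(=O)N1[C@@H](Cc2ccccc2)COC1=O)(C(C)C)C(C)C | intermediate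
13 | sodium (Z)-enolate of 12 | CC(C)[Si](O/C=C(\[O-])N1[C@@H](Cc2ccccc2)COC1=O)(C(C)C)C(C)C.[Na+] | intermediate
14 | (4S)-4-benzyl-3-[(2R)-3-[2,4-bis(benzyloxy)-6-bromophenyl]-2-(triisopropylsilyloxy)propanoyl]oxazolidin-2-one | O=C([C@H](O[Si](C(C)C)(C(C)C)C(C)C)Cc1c(Br)cc(OCc2ccccc2)cc1OCc1ccccc1)N1[C@@H](Cc2ccccc2)COC1=O | intermediate
15 | (2R)-3-[2,4-bis(benzyloxy)-6-bromophenyl]-N-methoxy-N-methyl-2-(triisopropylsilyloxy)propanamide | CON(C)C(=O)[C@H](O[Si](C(C)C)(C(C)C)C(C)C)Cc1c(Br)cc(OCc2ccccc2)cc1OCc1ccccc1 | intermediate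
16 | 4-bromocatechol | Oc1ccc(Br)cc1O | starting material
17 | 1,2-bis(benzyloxy)-4-bromobenzene | Brc1ccc(OCc2ccccc2)c(OCc2ccccc2)c1 | intermediate
18 | [3,4-bis(benzyloxy)phenyl]magnesium bromide | Br[Mg]c1ccc(OCc2ccccc2)c(OCc2ccccc2)c1 | intermediate
19 | (2R)-1-[3,4-bis(benzyloxy)phenyl]-3-[2,4-bis(benzyloxy)-6-bromophenyl]-2-(triisopropylsilyloxy)propan-1-one | O=C([C@H](O[Si](C(C)C)(C(C)C)C(C)C)Cc1c(Br)cc(OCc2ccccc2)cc1OCc1ccccc1)c1ccc(OCc2ccccc2)c(OCc2ccccc2)c1 | intermediate
20 | (1R,2R)-1-[3,4-bis(benzyloxy)phenyl]-3-[2,4-bis(benzyloxy)-6-bromophenyl]-2-(triisopropylsilyloxy)propan-1-ol | O[C@@H]([C@H](O[Si](C(C)C)(C(C)C)C(C)C)Cc1c(Br)cc(OCc2ccccc2)cc1OCc1ccccc1)c1ccc(OCc2ccccc2)c(OCc2ccccc2)c1 | intermediate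
21 | 3-O-triisopropylsilyl-5,7,3',4'-tetra-O-benzyl-(−)-epicatechin | CC(C)[Si](O[C@@H]1Cc2c(OCc3ccccc3)cc(OCc3ccccc3)cc2O[C@@H]1c1ccc(OCc2ccccc2)c(OCc2ccccc2)c1)(C(C)C)C(C)C | intermediate
22 | 5,7,3',4'-tetra-O-benzyl-(−)-epicatechin | O[C@@H]1Cc2c(OCc3ccccc3)cc(OCc3ccccc3)cc2O[C@@H]1c1ccc(OCc2ccccc2)c(OCc2ccccc2)c1 | intermediate
23 | syringic acid | COc1cc(C(=O)O)cc(OC)c1O | starting material
24 | benzyl 4-(benzyloxy)-3,5-dimethoxybenzoate | COc1cc(C(=O)OCc2ccccc2)cc(OC)c1OCc1ccccc1 | intermediate
25 | 4-(benzyloxy)-3,5-dimethoxybenzoic acid | COc1cc(C(=O)O)cc(OC)c1OCc1ccccc1 | intermediate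
26 | penta-O-benzyl derivative of the target | COc1cc(C(=O)O[C@@H]2Cc3c(OCc4ccccc4)cc(OCc4ccccc4)cc3O[C@@H]2c2ccc(OCc3ccccc3)c(OCc3ccccc3)c2)cc(OC)c1OCc1ccccc1 | intermediate
27 | (2R,3R)-2-(3,4-dihydroxyphenyl)-5,7-dihydroxychroman-3-yl 4-hydroxy-3,5-dimethoxybenzoate | COc1cc(C(=O)O[C@@H]2Cc3c(O)cc(O)cc3O[C@@H]2c2ccc(O)c(O)c2)cc(OC)c1O | target

**Step count**
- Total step count: 16.
- Longest linear sequence: 12 steps (1, 2, 3, 4, 7, 8, 10, 11, 12, 13, 15, 16) from 5-bromoresorcinol.

**Steps most likely to fail**

1. Step 12.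
   - What may go wrong: oxidative addition may be slow, so that hydrodebromination takes over. Alternatively, the hot base may drive the silyl group from O3 to the C2 alkoxide and open the five-membered closure through O3.
   - The fallback sets out from 19, skips steps 11 and 12, and comes back at 21. It closes ring C on the other side of O1.
   - Miyaura borylation of 19 (B2pin2, PdCl2(dppf), KOAc, dioxane, 80 °C) should give the pinacol boronate F1.
   - NaBO3·4H2O in THF–H2O at rt should turn it into the phenol ketone F2, which stands in equilibrium with its cyclic hemiketal.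
   - Et3SiH and BF3·OEt2 in CH2Cl2 at −78 → −40 °C should then effect an intramolecular reductive etherification. The cyclic oxocarbenium ion takes hydride on the face away from the C3 silyloxy group, which places ring B cis to O3 and gives 21.

2. Step 7.
   - What may go wrong: the electron-rich benzylic bromide may ionise and self-condense. The enolate may also break down on warming before the crowded C–C bond forms.
   - The fallback sets out from 2 and comes back at 15. It takes C3 from the chiral pool instead of an auxiliary.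
   - Iodination of 2 (NIS, MeCN, rt) para to one benzyloxy group should give 1,5-bis(benzyloxy)-3-bromo-2-iodobenzene F3.
   - Selective iodine–magnesium exchange (i-PrMgCl·LiCl, THF, −40 °C, kept cold to avoid aryne formation) should give the arylmagnesium chloride F4.
   - With CuI (10 mol %), F4 should open commercial methyl (R)-glycidate (COC(=O)[C@H]1CO1) at its CH2 terminus to give the (R)-α-hydroxy ester F5.
   - TIPSOTf and 2,6-lutidine should give the silyl ether ester F6, and MeNH(OMe)·HCl with i-PrMgCl (THF, −20 °C) should convert it into 15.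

3. Step 11.
   - What may go wrong: facial selectivity may be poor, or the very bulky hydride may stall at the crowded, electron-rich aryl ketone.
   - The fallback sets out from 19 and comes back at 20. It hands stereocontrol from the substrate to a catalyst.
   - It is a Noyori-type asymmetric transfer hydrogenation with RuCl(p-cymene)[(S,S)-TsDPEN] in the HCO2H–Et3N azeotrope at rt to 40 °C.
   - The (S,S) catalyst selects the aryl ketone face that corresponds here to the (R) carbinol, because C3 outranks ring B in the priority order. This is also the Felkin face, so catalyst and substrate are matched. No new compound arises.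

**Further compounds**
F1 | step 12 | (2R)-1-[3,4-bis(benzyloxy)phenyl]-3-[2,4-bis(benzyloxy)-6-(4,4,5,5-tetramethyl-1,3,2-dioxaborolan-2-yl)phenyl]-2-(triisopropylsilyloxy)propan-1-one | O=C([C@H](O[Si](C(C)C)(C(C)C)C(C)C)Cc1c(B2OC(C)(C)C(C)(C)O2)cc(OCc2ccccc2)cc1OCc1ccccc1)c1ccc(OCc2ccccc2)c(OCc2ccccc2)c1
F2 | step 12 | (2R)-1-[3,4-bis(benzyloxy)phenyl]-3-[2,4-bis(benzyloxy)-6-hydroxyphenyl]-2-(triisopropylsilyloxy)propan-1-one | O=C([C@H](O[Si](C(C)C)(C(C)C)C(C)C)Cc1c(O)cc(OCc2ccccc2)cc1OCc1ccccc1)c1ccc(OCc2ccccc2)c(OCc2ccccc2)c1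
F3 | step 7 | 1,5-bis(benzyloxy)-3-bromo-2-iodobenzene | Ic1c(Br)cc(OCc2ccccc2)cc1OCc1ccccc1
F4 | step 7 | [2,4-bis(benzyloxy)-6-bromophenyl]magnesium chloride | Cl[Mg]c1c(Br)cc(OCc2ccccc2)cc1OCc1ccccc1
F5 | step 7 | methyl (2R)-3-[2,4-bis(benzyloxy)-6-bromophenyl]-2-hydroxypropanoate | COC(=O)[C@H](O)Cc1c(Br)cc(OCc2ccccc2)cc1OCc1ccccc1
F6 | step 7 | methyl (2R)-3-[2,4-bis(benzyloxy)-6-bromophenyl]-2-(triisopropylsilyloxy)propanoate | COC(=O)[C@H](O[Si](C(C)C)(C(C)C)C(C)C)Cc1c(Br)cc(OCc2ccccc2)cc1OCc1ccccc1
F0 | step 11 | none | none
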